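**Assumption:** the target has no stereocentre and no stereogenic double bond (each prenyl olefin carries two methyl groups), so the SMILES defines one achiral compound and no stereocontrol is required.

**Retrosynthetic overview**
1. Target 10 ⇐ dipivalate 9 by ester methanolysis. No prenyl group is carried in on a building block.
2. Key step: both prenyl groups arrive at once by a twofold aromatic Claisen rearrangement of the 5,2'-bis(1,1-dimethylallyl) ether 8. Each ether has only one free ortho position, so C6 and C3' are the only possible destinations.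
3. 8 ⇐ bis(1,1-dimethylpropargyl) ether 7 (Lindlar) ⇐ 5,2'-diol 6 (twofold copper-catalysed tert-propargylation) ⇐ 2'-hydroxygenistein 5 (selective 7,4'-dipivaloylation).
4. 5 ⇐ phloroglucinol 1 + 2,4-dimethoxyphenylacetic acid 2 by one-pot acylation and formylative ring closure, then demethylation.
5. Ring order: rings A and B are bought; ring C (the pyranone) is the only ring formed, in step 1.

**Route**

Step 1
Reactants: 1 phloroglucinol; 2 2-(2,4-dimethoxyphenyl)acetic acid
Product: 4 5,7-dihydroxy-2',4'-dimethoxyisoflavone, via deoxybenzoin 3 (not isolated)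
Conditions: BF3·OEt2 (neat, as solvent), 85 °C, 1.5 h; then DMF, MsCl, 55 → 80 °C; poured into water
Reagents that add atoms: N,N-dimethylformamide, CN(C)C=O
Why: BF3-promoted Friedel–Crafts (Houben–Hoesch-type) C-acylation of the symmetric, highly nucleophilic phloroglucinol gives the deoxybenzoin as its boron chelate, whose activated methylene is formylated by the DMF/MsCl Vilsmeier-type iminium and closes onto an ortho phenol with loss of dimethylamine to form ring C, while the methyl ethers keep the future 2'-oxygen from cyclising onto the ketone.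

Step 2
Reactants: 4 5,7-dihydroxy-2',4'-dimethoxyisoflavone
Product: 5 2'-hydroxygenistein (5,7,2',4'-tetrahydroxyisoflavone)
Conditions: BBr3 (8 equiv), CH2Cl2, −78 °C → rt; H2O quench
Reagents that add atoms: none
Why: Lewis-acid ether cleavage in which BBr3 coordinates each anisole oxygen and bromide removes the methyl group by SN2, leaving the chromone untouched and releasing the tetraphenol on hydrolysis.

Step 3
Reactants: 5 2'-hydroxygenistein
Product: 6 5,2'-dihydroxy-7,4'-bis(pivaloyloxy)isoflavone
Conditions: PivCl (2.1 equiv), pyridine, −20 → 0 °C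
Reagents that add atoms: pivaloyl chloride, CC(C)(C)C(=O)Cl
Why: Chemoselective esterification in which the acidic 7-OH and the unhindered 4'-OH react with the bulky acyl chloride, whereas the 5-OH is locked in a six-membered hydrogen bond to the C4 carbonyl and the 2'-OH is both hydrogen-bonded to that carbonyl and shielded by the neighbouring chromone ring.

Step 4
Reactants: 6 5,2'-dihydroxy-7,4'-bis(pivaloyloxy)isoflavone
Product: 7 5,2'-bis[(2-methylbut-3-yn-2-yl)oxy]-7,4'-bis(pivaloyloxy)isoflavone
Conditions: 3-chloro-3-methylbut-1-yne (6 equiv), DBU (6 equiv), CuCl2·2H2O (10 mol %), MeCN, 0 °C → rt, argon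
Reagents that add atoms: 3-chloro-3-methylbut-1-yne, CC(C)(Cl)C#C
Why: Copper-catalysed propargylic etherification in which the copper acetylide of the tertiary chloride ionises to an electrophilic copper allenylidene that is captured at its tertiary carbon by the DBU-generated phenoxides, a process that accepts hindered and electron-poor phenols and leaves aryl pivalates alone.

Step 5
Reactants: 7 5,2'-bis[(2-methylbut-3-yn-2-yl)oxy]-7,4'-bis(pivaloyloxy)isoflavone
Product: 9 5,2'-dihydroxy-6,3'-diprenyl-7,4'-bis(pivaloyloxy)isoflavone, via bis(1,1-dimethylallyl) ether 8 (not isolated)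
Conditions: H2 (1 atm), Pd/CaCO3 poisoned with Pb(OAc)2 (Lindlar catalyst), quinoline, o-xylene, rt; filter through Celite; filtrate heated at 135 °C, 3 h
Reagents that add atoms: none
Why: Lindlar semihydrogenation turns both terminal alkynes into vinyl groups and the resulting tertiary allyl aryl ethers undergo a twofold aromatic Claisen ([3,3]-sigmatropic) rearrangement in which each ether has a single open ortho position (C6 for the 5-O ether because C4a is ring-fused, C3' for the 2'-O ether because C1' bears the chromone), so allylic transposition delivers normal prenyl groups exactly at C6 and C3' and enolisation restores the 5- and 2'-phenols.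

Step 6
Reactants: 9 5,2'-dihydroxy-6,3'-diprenyl-7,4'-bis(pivaloyloxy)isoflavone
Product: 10 target
Conditions: K2CO3 (4 equiv), MeOH, 40 °C, argon; aq. NH4Cl work-up
Reagents that add atoms: none
Why: Base-mediated transesterification (methanolysis) of the two aryl pivalates, whose phenoxide leaving groups make them far more labile than the chromone toward methoxide, under non-acidic conditions that cannot cyclise the ortho-prenyl phenols to chromans.

**Compound list**
1 | phloroglucinol (benzene-1,3,5-triol) | Oc1cc(O)cc(O)c1 | starting material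
2 | 2-(2,4-dimethoxyphenyl)acetic acid | COc1ccc(CC(=O)O)c(OC)c1 | starting material
3 | 2-(2,4-dimethoxyphenyl)-1-(2,4,6-trihydroxyphenyl)ethan-1-one (deoxybenzoin, not isolated) | COc1ccc(CC(=O)c2c(O)cc(O)cc2O)c(OC)c1 | intermediate
4 | 5,7-dihydroxy-2',4'-dimethoxyisoflavone | COc1ccc(-c2coc3cc(O)cc(O)c3c2=O)c(OC)c1 | intermediate
5 | 2'-hydroxygenistein (5,7,2',4'-tetrahydroxyisoflavone) | Oc1ccc(-c2coc3cc(O)cc(O)c3c2=O)c(O)c1 | intermediate
6 | 5,2'-dihydroxy-7,4'-bis(pivaloyloxy)isoflavone | CC(C)(C)C(=O)Oc1ccc(-c2coc3cc(OC(=O)C(C)(C)C)cc(O)c3c2=O)c(O)c1 | intermediate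
7 | 5,2'-bis[(2-methylbut-3-yn-2-yl)oxy]-7,4'-bis(pivaloyloxy)isoflavone | C#CC(C)(C)Oc1cc(OC(=O)C(C)(C)C)ccc1-c1coc2cc(OC(=O)C(C)(C)C)cc(OC(C)(C)C#C)c2c1=O | intermediate
8 | 5,2'-bis[(2-methylbut-3-en-2-yl)oxy]-7,4'-bis(pivaloyloxy)isoflavone (not isolated) | C=CC(C)(C)Oc1cc(OC(=O)C(C)(C)C)ccc1-c1coc2cc(OC(=O)C(C)(C)C)cc(OC(C)(C)C=C)c2c1=O | intermediate
9 | 5,2'-dihydroxy-6,3'-bis(3-methylbut-2-en-1-yl)-7,4'-bis(pivaloyloxy)isoflavone | CC(C)=CCc1c(OC(=O)C(C)(C)C)ccc(-c2coc3cc(OC(=O)C(C)(C)C)c(CC=C(C)C)c(O)c3c2=O)c1O | intermediate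
10 | target | CC(C)=CCc1c(O)ccc(-c2coc3cc(O)c(CC=C(C)C)c(O)c3c2=O)c1O | target

**Totals**
Total step count: 6. Longest linear sequence: 6 steps (1 and 2 → 10).

**Three steps most likely to fail, each with a fallback**

Step 3 (selective 7,4'-dipivaloylation). The 4'-OH versus 2'-OH discrimination rests only on sterics and a hydrogen bond and may give mixtures. The fallback builds the distinction into the ring B fragment instead; it sets out from 1 and comes back at 6. 3-Methoxyphenol is condensed with glyoxylic acid (aq. NaOH, rt, para to the phenoxide) to give racemic 4-hydroxy-2-methoxymandelic acid F1. Reduction of the benzylic hydroxyl (SnCl2·2H2O, conc. HCl, 80 °C) gives 2-(4-hydroxy-2-methoxyphenyl)acetic acid F2. F2 and 1 in BF3·OEt2 at 85 °C give the deoxybenzoin 2-(4-hydroxy-2-methoxyphenyl)-1-(2,4,6-trihydroxyphenyl)ethan-1-one F3, not isolated, which DMF/MsCl closes to 5,7,4'-trihydroxy-2'-methoxyisoflavone F4. In F4 the only unchelated hydroxyls are at C7 and C4', so PivCl/pyridine gives 5-hydroxy-2'-methoxy-7,4'-bis(pivaloyloxy)isoflavone F5 without any selectivity question. BBr3 (CH2Cl2, −78 → 0 °C) then cleaves the single methyl ether while the aryl pivalates survive, giving 6.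

Step 4 (tertiary propargyl etherification of the chelated 5-OH and the hindered 2'-OH). The 5-phenoxide is a poor nucleophile and may bind copper. The fallback replaces the tertiary electrophile by an SN2-active one and moves the dimethyl substitution to the end; it sets out from 6 and comes back at 9. Allyl bromide (K2CO3, acetone, reflux) gives 5,2'-bis(allyloxy)-7,4'-bis(pivaloyloxy)isoflavone F6. A twofold thermal Claisen rearrangement (N,N-diethylaniline, 200 °C), with the same single-ortho-position regiocontrol, gives 6,3'-diallyl-5,2'-dihydroxy-7,4'-bis(pivaloyloxy)isoflavone F7. Twofold cross-metathesis with 2-methylbut-2-ene (second-generation Grubbs catalyst RuCl2(=CHPh)(H2IMes)(PCy3), CH2Cl2, 40 °C) converts both allyl groups into prenyl groups and gives 9.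

Step 5 (Lindlar reduction and double Claisen). The risks are over-reduction of the vinyl groups and thermal loss of isoprene from the tertiary ethers in competition with rearrangement. The fallback avoids tertiary ethers and sigmatropy altogether; it sets out from 6 and comes back at 9. Prenyl bromide (K2CO3, acetone, reflux) gives 5,2'-bis(3-methylbut-2-enyloxy)-7,4'-bis(pivaloyloxy)isoflavone F8. An acid-clay-promoted [1,3] oxygen-to-carbon prenyl shift through a tight ion pair (montmorillonite K10 clay, Al2Si4O10(OH)2·nH2O, CH2Cl2, 0 °C → rt) returns each prenyl group to the adjacent free ortho carbon (C6 and C3') and gives 9 after chromatographic removal of para-shifted and chroman by-products.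

**Further compounds**
F1 | step 3 | 2-hydroxy-2-(4-hydroxy-2-methoxyphenyl)acetic acid (racemic) | COc1cc(O)ccc1C(O)C(=O)O
F2 | step 3 | 2-(4-hydroxy-2-methoxyphenyl)acetic acid | COc1cc(O)ccc1CC(=O)O
F3 | step 3 | 2-(4-hydroxy-2-methoxyphenyl)-1-(2,4,6-trihydroxyphenyl)ethan-1-one | COc1cc(O)ccc1CC(=O)c1c(O)cc(O)cc1O
F4 | step 3 | 5,7,4'-trihydroxy-2'-methoxyisoflavone | COc1cc(O)ccc1-c1coc2cc(O)cc(O)c2c1=O
F5 | step 3 | 5-hydroxy-2'-methoxy-7,4'-bis(pivaloyloxy)isoflavone | COc1cc(OC(=O)C(C)(C)C)ccc1-c1coc2cc(OC(=O)C(C)(C)C)cc(O)c2c1=O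
F6 | step 4 | 5,2'-bis(allyloxy)-7,4'-bis(pivaloyloxy)isoflavone | C=CCOc1cc(OC(=O)C(C)(C)C)ccc1-c1coc2cc(OC(=O)C(C)(C)C)cc(OCC=C)c2c1=O
F7 | step 4 | 6,3'-diallyl-5,2'-dihydroxy-7,4'-bis(pivaloyloxy)isoflavone | C=CCc1c(OC(=O)C(C)(C)C)ccc(-c2coc3cc(OC(=O)C(C)(C)C)c(CC=C)c(O)c3c2=O)c1O
F8 | step 5 | 5,2'-bis(3-methylbut-2-enyloxy)-7,4'-bis(pivaloyloxy)isoflavone | CC(C)=CCOc1cc(OC(=O)C(C)(C)C)ccc1-c1coc2cc(OC(=O)C(C)(C)C)cc(OCC=C(C)C)c2c1=O
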